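Readings and results were computed for substances that don't exist, and the scatter is random.

The dawn run ended at 40.9% of target and the spring run, with the same reagent charge and more substrate, at 21.7%. We reckon the new flasks from that pair.

| flask | substrate | reagent | remark | time |
|---|---|---|---|---|
| dawn | 0.026 M | 0.070 M | run made earlier |  |
| spring | 0.15 M | 0.070 M | run made earlier |  |
| autumn | 0.10 M | 0.096 M | run made earlier |  |
| south-east | 0.050 M | 0.0700 M |  | 15 h |
| north-east | 0.10 M | 0.0700 M |  | 15 h |
| south-west | 0.030 M | 0.300 M |  | 15 h |
| north-west | 0.060 M | 0.300 M |  | 15 h |
| north | 0.20 M | 0.0400 M |  | 15 h |
| south | 0.20 M | 0.0700 M |  | 15 h |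

| run | time / h | target / % |
|---|---|---|
| dawn | 1.33 | 14.3 |
| dawn | 3.00 | 24.5 |
| dawn | 6.00 | 33.9 |
| dawn | 15.0 | 40.9 |
| spring | 1.33 | 10.8 |
| spring | 3.00 | 14.8 |
| spring | 6.00 | 18.6 |
| spring | 15.0 | 21.7 |
| autumn | 2.00 | 19.4 |
| autumn | 5.00 | 28.0 |
| autumn | 10.0 | 32.3 |
| autumn | 15.0 | 33.6 |

(standard deviation of a reading: 0.3 percentage points)

1. the flasks put in order of amount of target, in percent of the substrate charged, best first, at 15 h (south-east / north-east / south-west / north-west / north / south)
2. the amount of target, in percent of the substrate charged of the flask you put first, at 15 h
3. the amount of target, in percent of the substrate charged of the flask you put last, at 15 h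

- percentages count the substrate that a species holds: one side product B or side product C counts as two
- what may be going on: substrate + reagent -> target; substrate -> side product A; 2 substrate -> side product B; substrate + target -> side product C; substrate -> decomposition product

The autumn run moved from 32.3% to 33.6% over its last two readings, so we treat readings at 15 h as finished. We take substrate to go to target at a rate proportional to substrate times reagent, to go by itself at first order, and to go in pairs at a rate proportional to the square of the substrate. Take the odds against target, which is the inverse of the selectivity, and multiply them by the reagent charge to get the loss load. Yield is then reagent over reagent plus load.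

At any moment the load is a floor plus a pair term in the substrate present. Substrate falls from its charge towards nil, so we treat the pair term as a correction and average it at half its starting size. Dawn gives a load of 0.101 M and spring 0.253 M. Each unit of substrate charged therefore adds 1.22, and the load floor 0.0694 M is the reagent concentration at which target and first-order loss tie. Floor plus that term gives autumn 33.4%, against 33.6% read.

South-west charges 10.0 times as much reagent as substrate, so its target route is pseudo-first-order. With the floor as its load we reckon south-west at 81.2%, the upper edge of our estimated bracket. With the pair term held at its starting size we reckon it at 67.8%, the lower edge. The averaged load 0.106 M gives 73.9%. The same sum gives north-west 67.8%, south-east 34.9%, north-east 26.8%, south 18.2% and north 11.3%, a falling order. At that figure north turns 56.6% of its reagent into target while the rule holds reagent at its charge, so we read north as high.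

The forecast gave south-west > north-west > south-east > north-east > south > north, with 72% inside our bracket and 11.8% last, noting that “High-reagent flasks are extrapolated”.

The flasks give south-west > north-west > south-east > north-east > south > north, with south-west at 75.5%, inside the bracket, and north at 10.5%.

    substrate + reagent → target (k = 0.0316 M⁻¹ min⁻¹)
    substrate → side product A (k = 0.00200 min⁻¹)
    2 substrate → side product B (k = 0.0256 M⁻¹ min⁻¹)
    substrate + target → side product C (k = 0.00758 M⁻¹ min⁻¹)
    substrate → decomposition product (k = 1.18 × 10⁻⁶ min⁻¹)

The neighbour is south-west with substrate raised to 0.075 M, so that its reagent charge is 4.00 equiv. The floor stays at 0.0694 M and the load grows from 0.106 M to 0.161 M, so the same sum gives 65.1%. The flask gives 66.8%. Side product A stands at 15.8% there against 16.7% in south-west, while side product B stands at 14.2% against 6.24%.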